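If a first end group can meet either a second end group or the protic impurity, I reckon the share it gives to each from the ratio of those two partners at that moment, so I want that weighting from the earlier runs.

| flask | first end groups | second end groups | protic impurity | remark | time |
|---|---|---|---|---|---|
| spring | 0.46 M | 0.469 M | 0.046 M | run made earlier |  |
| autumn | 0.64 M | 0.469 M | 0.046 M | run made earlier |  |
| dusk | 1 M | 0.469 M | 0.046 M | run made earlier |  |
| dawn | 0.46 M | 0.94 M | 0.046 M | run made earlier |  |
| gamma | 0.46 M | 0.469 M (in portions, 4, over 3.0 min) | 0.0460 M | first portion at the start, last at 3.0 min | 5.0 min |
| beta | 0.46 M (fed, over 20 s) | 0.469 M | 0.0460 M | all else is in the flask from the start; the feed brings no volume worth counting | 5.0 min |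
| epsilon | 0.46 M | 0.469 M | 0.0460 M | everything together at the start | 5.0 min |
| zeta | 0.46 M (fed, over 3.0 min) | 0.469 M | 0.0460 M | all else is in the flask from the start; the feed brings no volume worth counting | 5.0 min |
| alpha | 0.46 M | 0.469 M (fed, over 3.0 min) | 0.0460 M | all else is in the flask from the start; the feed brings no volume worth counting | 5.0 min |

- spring (time / min: links / %): 0.333: 70; 1.00: 87; 2.00: 90; 2.50: 89; 4.00: 93; 5.00: 91
- autumn (time / min: links / %): 0.250: 57; 0.417: 65; 0.667: 68; 1.00: 67; 2.00: 70; 3.00: 71
- dusk (time / min: links / %): 0.250: 44; 0.417: 48; 0.667: 48; 1.00: 47; 2.00: 47; 3.00: 44
- dawn (time / min: links / %): 0.667: 97; 1.33: 100; 2.00: 100; 2.50: 99; 3.00: 98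

(scatter of a reading: 1.5 percentage points)

1. the flask that comes out highest in amount of links, in percent of the first end groups charged, or "all alike" when all lie within 1.5 percentage points (gamma / beta / epsilon / zeta / alpha / all alike)
2. links at the end, in percent of the first end groups charged, gamma
3. links at the end, in percent of the first end groups charged, beta
4. links at the end, in percent of the first end groups charged, epsilon
5. links at the end, in percent of the first end groups charged, zeta
6. links at the end, in percent of the first end groups charged, alpha



Dusk, with first end groups in excess, reads 0.470 M of links at 2.00 min, close to its charge of second end groups, so I let the impurity compete for first end groups instead. It can take at most its charge over theirs, a cap of 10.0%. Dawn, from 1.33 min on, falls short of full yield by 0.75 percentage points, while its second end groups average about 0.710 M. That gives a selectivity factor of 8.64, the rate of link formation over that of quenching at equal amounts of second end groups and impurity. It is a rough reading, since the scatter of that mean, 0.75 points, is as large as the shortfall.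

At the start of epsilon, my factor puts links ahead of quenching 88.1 to one, but that lead shrinks as second end groups are used. Epsilon is the spring recipe, whose last readings are 93% and 91%, so I put it highest, with beta close behind. For alpha and gamma, whose second end groups arrive over 3.0 min, I expect quenching near the cap and links near 90.0%. I leave zeta unranked.

The forecast says all alike, with 92.2% for epsilon, 92.2% for alpha, 92.2% for gamma and 91.9% for zeta, since “all flasks land near 92%”, and I differ from it on the ranking and on alpha and gamma.

Epsilon comes out highest at 92.0%, with beta 90.4%, alpha 87.4%, gamma 87.1% and zeta 77.8%.

    first end groups + protic impurity → quenched substrate (k = 4.60 L mol⁻¹ min⁻¹)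
    second end groups ⇌ dormant form (K = 1.90, k = 0.320 min⁻¹)
    first end groups + second end groups → links + by-product (k = 18.0 L mol⁻¹ min⁻¹)
    links → over-reaction product (k = 2.70 × 10⁻⁴ min⁻¹)

Alpha holds 9.70% as quenched substrate, near the cap, against 5.99% in epsilon. By my factor, the two rates tie at 0.005325 M of second end groups with the impurity at its charge, and epsilon's mean over its first 3.0 min, 0.0547 M, stands 10.3 times above that.

In the neighbour of epsilon with 1.9 M of second end groups, the factor gives a loss of 0.319%, so links near 99.7%. The computed flask gives 99.2%, with 0.687% quenched.

Readings and results were generated by integration for substances that don't exist.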